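The five flasks carry the same amounts of free monomer and initiator and differ in their loading of radical scavenger, so you need to know how much scavenger buys how much delay.

common to all: free monomer 0.11 M; initiator 0.22 mol%

| run | radical scavenger | remark | time |
|---|---|---|---|
| ochre | 0.058 mol% | run made earlier |  |
| amber | 0.17 mol% | run made earlier |  |
| violet | 0.66 mol% | run made earlier |  |
| south | 0.3 mol% |  | 80 min |
| north-west | 0.12 mol% |  | 80 min |
| north | 0.2 mol% |  | 80 min |
| east | 0.6 mol% |  | 80 min |
| south-east | 0.05 mol% |  | 80 min |

| run | time / min | monomer in chains / % |
|---|---|---|
| ochre | 5.00 | 1 |
| ochre | 8.00 | 0 |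
| ochre | 15.0 | 8 |
| ochre | 30.0 | 17 |
| ochre | 60.0 | 35 |
| amber | 12.0 | 2 |
| amber | 25.0 | 0 |
| amber | 30.0 | 1 |
| amber | 50.0 | 14 |
| amber | 60.0 | 19 |
| violet | 5.00 | 1 |
| violet | 15.0 | 0 |
| violet | 25.0 | 0 |
| violet | 40.0 | 0 |
| violet | 60.0 | 2 |

(scatter of a reading: 2 percentage points)

* ranking by amount of monomer in chains, in percent of the free monomer charged, from high to low, at 80 min (south / north-west / north / east / south-east)
* the amount of monomer in chains, in percent of the free monomer charged of the flask you put first, at 80 min
* the amount of monomer in chains, in percent of the free monomer charged of the flask you put last, at 80 min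

Work in the logarithm of the fraction of free monomer left, taking each rung of time in order. The last two ochre readings, each with a scatter of 2 percentage points, give the climb of that logarithm as a reading:

growth constant = 0.00815 min⁻¹

Running that line back from the last reading of ochre and of amber, with the same growth constant taken for amber, gives the first rungs, the lags (induction periods), as estimates from scattered readings:

ochre lag = 7.13 min

amber lag = 34.1 min

Amber starts later than ochre, and violet reads 2% at 60.0 min, so you can take scavenger as buying delay. The next rung is the asked 80 min, and the last is the growth time, 123 min, which is longer, so a flask read at 80 min has not yet had one growth time.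

Now carry one quantity forward, the burnable loading, by which I mean the loading of scavenger whose lag ends exactly at 80 min on the straight line through the two lags, with the initiator held at 0.22 mol%:

0.36 mol%

I reckon that below it the logarithm reached at 80 min shrinks in step with the distance from the burnable loading, so my ranking from high to low follows the loading upward: south-east, north-west, north, south, east. South lies below the burnable loading, while east lies above it and so, by my reckoning, is still in its lag. For south-east I reckon:

45.6%

The forecast gives south-east > north-west > north > south > east, with 44% first and 0% last, against my 45.6% for south-east, and its ground is “Scavenger therefore sets the delay, not the later rate.”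

The flasks give south-east > north-west > north > south > east, with 41.4% in south-east and 0.353% in east.

    2 growing radical → dead chain (k = 7.00 × 10⁷ M⁻¹ s⁻¹)
    free monomer + initiating radical → growing radical + monomer in chains (k = 3.10 × 10⁵ M⁻¹ s⁻¹)
    initiator → 2 initiating radical (k = 0.0170 min⁻¹)
    growing radical + radical scavenger → ended chains (k = 1.70 × 10⁷ M⁻¹ s⁻¹)
    free monomer + growing radical → monomer in chains + growing radical, rate k5*[growing radical]*[free monomer] (k = 3.30 × 10⁵ M⁻¹ min⁻¹)

At 80.0 min east still holds 45% of its scavenger and 6.90 × 10⁻¹² M of growing radical, against 0% and 1.59 × 10⁻⁸ M in south-east, a ratio of 2300. By then east has burned 0.33 mol% of scavenger, a little below the burnable loading of 0.36 mol%, while south, charged with 0.3 mol%, has 0% left and stands at a conversion of free monomer of 7.27%.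

(The earlier runs and the new flask are calculated with constants of no real substance, and the scatter is random.)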